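**Retrosynthetic overview**

1. Target 14 ⇐ bis‑benzyl ether 13 by global hydrogenolysis.
2. Both aryl–CH2 bonds are cut (sp2–sp3 Negishi couplings), giving aryl bromides 7 and 12 plus a C6 unit with differentiated ends (iodo‑acetate 5).
3. The target is the "pseudo‑meso" (erythro) dimethylbutane, so 5 ⇐ monoacetate 4 ⇐ lipase desymmetrisation of meso diol 3; this one enzymatic step fixes the absolute configuration of both stereocentres.
4. 3 ⇐ LiAlH4 reduction of the cis anhydride 2 ⇐ syn hydrogenation of 2,3‑dimethylmaleic anhydride 1.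
5. No ring is built: both arenes come intact from bromophenols, and the only other ring (the anhydride) is opened in step 2.

Assumption: the lipase acetylates the CH2OH on the (S)-carbon of the meso diol (by analogy with 2‑methylpropane‑1,3‑diol; not confirmed for this substrate), giving (2S,3R)-4. If it gives ent‑4, use 12 in step 6 and 7 in step 10; the same target results.

**Route**

Step 1
Reactants: 1, 2,3‑dimethylmaleic anhydride
Product: 2, cis‑(3R,4S)-3,4‑dimethyloxolane‑2,5‑dione (meso‑2,3‑dimethylsuccinic anhydride)
Conditions: H2 (4 atm), 10% Pd/C, EtOAc, rt; recrystallise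
Reagents that add atoms: none
Why: Heterogeneous catalytic hydrogenation adds both hydrogens syn to one face, giving the cis (meso, achiral) anhydride; only relative configuration is created here.

Step 2
Reactants: 2, meso‑2,3‑dimethylsuccinic anhydride
Product: 3, (2R,3S)-2,3‑dimethylbutane‑1,4‑diol (meso)
Conditions: LiAlH4 (excess), THF, 0 °C → reflux; Fieser work‑up
Reagents that add atoms: none
Why: Exhaustive hydride reduction of the anhydride to the 1,4‑diol does not touch the two C–H stereocentres, so the meso relationship is kept.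

Step 3
Reactants: 3, meso‑2,3‑dimethylbutane‑1,4‑diol
Product: 4, (2S,3R)-4‑hydroxy‑2,3‑dimethylbutyl acetate
Conditions: lipase (Burkholderia cepacia lipase, immobilised), vinyl acetate, MTBE, 0–20 °C; stop once the diol is consumed and ~10% diacetate has formed
Reagents that add atoms: vinyl acetate, C=COC(C)=O
Why: Lipase‑catalysed irreversible transesterification (enzymatic desymmetrisation of a meso diol) acylates one enantiotopic CH2OH, so this catalytic asymmetric step sets the absolute configuration of both stereocentres; slight over‑acylation removes the minor enantiomer as diacetate and raises the ee.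

Step 4
Reactants: 4, (2S,3R)-4‑hydroxy‑2,3‑dimethylbutyl acetate
Product: 5, (2S,3R)-4‑iodo‑2,3‑dimethylbutyl acetate
Conditions: I2, PPh3, imidazole, CH2Cl2, 0 °C → rt (run directly on fresh 4)
Reagents that add atoms: iodine, II
Why: Appel‑type iodination of the primary alcohol under near‑neutral conditions leaves the acetate and both stereocentres untouched, and removes the free OH before 1,4‑acyl migration can racemise 4.

Step 5
Reactants: 6, 4‑bromo‑2‑methoxyphenol
Product: 7, 1‑(benzyloxy)-4‑bromo‑2‑methoxybenzene
Conditions: BnBr, K2CO3, DMF, 60 °C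
Reagents that add atoms: benzyl bromide, BrCc1ccccc1
Why: Williamson etherification of the phenoxide masks the acidic OH for the organozinc step.

Step 6
Reactants: 5, (2S,3R)-4‑iodo‑2,3‑dimethylbutyl acetate; 7, 1‑(benzyloxy)-4‑bromo‑2‑methoxybenzene
Product: 8, (2S,3S)-4‑[4‑(benzyloxy)-3‑methoxyphenyl]-2,3‑dimethylbutyl acetate
Conditions: (i) Zn dust (BrCH2CH2Br/TMSCl‑activated), DMA, 40 °C; (ii) 7, Pd(OAc)2 (2 mol%), SPhos (4 mol%), THF–DMA, 50 °C
Reagents that add atoms: none (both partners are the listed reactants)
Why: Zinc insertion into the primary C–I bond followed by Negishi coupling forms the aryl–CH2 bond; the alkylzinc tolerates the acetate, and the stereocentres are β/γ to the metal so they are not affected (the S,S label is a CIP priority change only).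

Step 7
Reactants: 8, the aryl acetate
Product: 9, (2S,3S)-4‑[4‑(benzyloxy)-3‑methoxyphenyl]-2,3‑dimethylbutan‑1‑ol
Conditions: K2CO3, MeOH, rt
Reagents that add atoms: none
Why: Zemplén‑type methanolysis removes the acetate; nothing else in 8 is base‑sensitive and no stereocentre is α to a carbonyl.

Step 8
Reactants: 9, the primary alcohol
Product: 10, 1‑(benzyloxy)-4‑[(2S,3S)-4‑iodo‑2,3‑dimethylbutyl]-2‑methoxybenzene
Conditions: I2, PPh3, imidazole, CH2Cl2, 0 °C → rt
Reagents that add atoms: iodine, II
Why: Appel‑type iodination of the remaining primary alcohol; aryl benzyl and methyl ethers are inert.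

Step 9
Reactants: 11, 4‑bromo‑2,6‑dimethoxyphenol
Product: 12, 2‑(benzyloxy)-5‑bromo‑1,3‑dimethoxybenzene
Conditions: BnBr, K2CO3, DMF, 60 °C
Reagents that add atoms: benzyl bromide, BrCc1ccccc1
Why: Williamson etherification; the hindered phenoxide still alkylates cleanly with the reactive benzylic halide in DMF.

Step 10
Reactants: 10, the alkyl iodide; 12, 2‑(benzyloxy)-5‑bromo‑1,3‑dimethoxybenzene
Product: 13, 2‑(benzyloxy)-5‑[(2R,3S)-4‑[4‑(benzyloxy)-3‑methoxyphenyl]-2,3‑dimethylbutyl]-1,3‑dimethoxybenzene
Conditions: (i) Zn dust (activated), DMA, 40 °C; (ii) 12, Pd(OAc)2 (2 mol%), SPhos (4 mol%), THF–DMA, 50 °C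
Reagents that add atoms: none (both partners are the listed reactants)
Why: A second Negishi sp3–sp2 coupling attaches the syringyl ring to the arm that carried the acetate, so the enzymatic differentiation of the two ends becomes the guaiacyl/syringyl difference; the bromide has no ortho substituents and the stereocentres are untouched.

Step 11
Reactants: 13, the bis‑benzyl ether
Product: 14, 4‑[(2S,3R)-4‑(4‑hydroxy‑3,5‑dimethoxyphenyl)-2,3‑dimethylbutyl]-2‑methoxyphenol (target)
Conditions: H2 (1 atm), 10% Pd/C, EtOAc–MeOH, rt
Reagents that add atoms: none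
Why: Hydrogenolysis cleaves both aryl benzyl ethers; the molecule has no other reducible group and the stereocentres are not benzylic.

**Compound list**

1 | 2,3‑dimethylmaleic anhydride | CC1=C(C)C(=O)OC1=O | starting material
2 | cis‑(3R,4S)-3,4‑dimethyloxolane‑2,5‑dione (meso) | C[C@@H]1[C@H](C)C(=O)OC1=O | intermediate
3 | (2R,3S)-2,3‑dimethylbutane‑1,4‑diol (meso) | OC[C@H](C)[C@H](C)CO | intermediate
4 | (2S,3R)-4‑hydroxy‑2,3‑dimethylbutyl acetate | OC[C@H](C)[C@H](C)COC(C)=O | intermediate
5 | (2S,3R)-4‑iodo‑2,3‑dimethylbutyl acetate | IC[C@H](C)[C@H](C)COC(C)=O | intermediate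
6 | 4‑bromo‑2‑methoxyphenol | COc1cc(Br)ccc1O | starting material
7 | 1‑(benzyloxy)-4‑bromo‑2‑methoxybenzene | COc1cc(Br)ccc1OCc1ccccc1 | intermediate
8 | (2S,3S)-4‑[4‑(benzyloxy)-3‑methoxyphenyl]-2,3‑dimethylbutyl acetate | COc1cc(C[C@H](C)[C@H](C)COC(C)=O)ccc1OCc1ccccc1 | intermediate
9 | (2S,3S)-4‑[4‑(benzyloxy)-3‑methoxyphenyl]-2,3‑dimethylbutan‑1‑ol | COc1cc(C[C@H](C)[C@H](C)CO)ccc1OCc1ccccc1 | intermediate
10 | 1‑(benzyloxy)-4‑[(2S,3S)-4‑iodo‑2,3‑dimethylbutyl]-2‑methoxybenzene | COc1cc(C[C@H](C)[C@H](C)CI)ccc1OCc1ccccc1 | intermediate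
11 | 4‑bromo‑2,6‑dimethoxyphenol | COc1cc(Br)cc(OC)c1O | starting material
12 | 2‑(benzyloxy)-5‑bromo‑1,3‑dimethoxybenzene | COc1cc(Br)cc(OC)c1OCc1ccccc1 | intermediate
13 | 2‑(benzyloxy)-5‑[(2R,3S)-4‑[4‑(benzyloxy)-3‑methoxyphenyl]-2,3‑dimethylbutyl]-1,3‑dimethoxybenzene | COc1cc(C[C@H](C)[C@H](C)Cc2cc(OC)c(OCc3ccccc3)c(OC)c2)ccc1OCc1ccccc1 | intermediate
14 | 4‑[(2S,3R)-4‑(4‑hydroxy‑3,5‑dimethoxyphenyl)-2,3‑dimethylbutyl]-2‑methoxyphenol | COc1cc(C[C@H](C)[C@H](C)Cc2cc(OC)c(O)c(OC)c2)ccc1O | target

**Totals**

Total steps: 11. Longest linear sequence: 9 (steps 1, 2, 3, 4, 6, 7, 8, 10, 11); steps 5 and 9 are one‑step side branches.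

**Steps most likely to fail**

1. Step 3 (lipase desymmetrisation): the ee may be insufficient on this flexible acyclic meso diol, and 4 can racemise by 1,4‑acyl migration. Fallback: run the enzyme in the hydrolytic direction. Peracetylate 3 and let a lipase or esterase hydrolyse one enantiotopic acetate of the meso diacetate in pH 7 buffer. This typically gives the antipodal monoacetate, which is handled by reversing the order of 7 and 12.

2. Step 6 (first Negishi coupling; the same concern applies to step 10): zinc insertion may be incomplete, or the alkylzinc may protonate or homocouple. Fallback: change the bond‑forming manifold to a Cu‑catalysed Kochi coupling. Silylate 4 (TBSCl), remove the acetate, tosylate, and couple with the arylmagnesium bromide using Li2CuCl4. This activates the other arm first, so the syringyl Grignard is used first, and the guaiacyl one after TBAF and tosylation.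

3. Step 1 (hydrogenation of a tetrasubstituted alkene): the reaction may be sluggish, or alkene isomerisation on Pd may leak some trans (racemic) anhydride, which would end up as the threo diastereomer. Fallback: skip the hydrogenation and start from commercial, achiral meso‑2,3‑dimethylsuccinic acid, reducing it directly with LiAlH4 to diol 3.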